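**Plan**

- Flavan numbering is used for both halves. Unit A is the all-cis (2R,3R,4R) half and unit B is the 2,3-trans-3,4-cis (2S,3R,4R) half; they are joined C4–O–C4.
- Enabling feature: ring C of unit A (O1, C2, C3, C4, C4a, C8a) is a 4-alkoxychroman. Its C4 carries the ether oxygen to unit B, and C4a lies ortho to the O1-bearing C8a of ring A. This is the cycloadduct pattern of an alkoxy-o-quinone methide of ring A with a Z-configured 2-arylethenyl ester.
- Retrosynthetic cuts, in order: six aryl benzyl ethers, one silyl ether and one pivalate; then C3–C4 and O1–C2 of unit A together; then the acetal carbon back to an aryl ester of the unit B 4-ol; then O1–C2 of unit B (chalcone epoxide) and the chalcone C=C.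
- Forward order: ring C of unit B closes first. The ring A carbon of unit A is then attached by acylation and taken to the α-acetoxy ether. Ring C of unit A closes last by [4+2].
- Stereochemistry: unit B C2/C3 come from a Juliá–Colonna epoxide (C2 by inversion) and C4 from hydride delivery anti to the 3-silyloxy group. Unit A C2/C3 come from the Z-alkene, the all-cis array from endo addition to the E-heterodiene, and the absolute sense from the unit B alkoxy group on the methide carbon.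

Key step: step 15

Remark on the chemistry: the secondary hydroxyl of unit B is carried as a triisopropylsilyl ether, so that the last hydrogenolysis meets aryl benzyl ethers only and the silyloxy group can shield one face of the heterodiene; 2',3',4'-trihydroxyacetophenone is taken as a purchasable starting material.

**Route**

Step 1
Reactants: 1 1-(2,3,4-trihydroxyphenyl)ethan-1-one
Product: 2 1-[3,4-bis(benzyloxy)-2-hydroxyphenyl]ethan-1-one
Conditions: BnBr (2.1 equiv), K2CO3, acetone, reflux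
Reagents that add atoms: benzyl bromide, BrCc1ccccc1
Why: Williamson ether synthesis in which the 2-hydroxyl, held in a hydrogen bond to the ketone, is the least reactive phenol, so the 3- and 4-hydroxyls should be alkylated selectively.

Step 2
Reactants: 2 1-[3,4-bis(benzyloxy)-2-hydroxyphenyl]ethan-1-one
Product: 3 1-[3,4-bis(benzyloxy)-2-(methoxymethoxy)phenyl]ethan-1-one
Conditions: NaH, MOMCl, DMF, 0 °C to rt
Reagents that add atoms: chloromethyl methyl ether, COCCl
Why: Williamson-type O-alkylation that masks the chelated phenol as an acetal, because a free 2'-phenol would cyclise or be oxidised under the basic peroxide conditions of step 4.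

Step 3
Reactants: 3 1-[3,4-bis(benzyloxy)-2-(methoxymethoxy)phenyl]ethan-1-one; 4 4-(benzyloxy)benzaldehyde
Product: 5 (E)-1-[3,4-bis(benzyloxy)-2-(methoxymethoxy)phenyl]-3-[4-(benzyloxy)phenyl]prop-2-en-1-one
Conditions: KOH, EtOH–THF, rt
Reagents that add atoms: none
Why: Claisen–Schmidt condensation, whose aldol adduct dehydrates by E1cB elimination to the conjugated E-enone.

Step 4
Reactants: 5 (E)-1-[3,4-bis(benzyloxy)-2-(methoxymethoxy)phenyl]-3-[4-(benzyloxy)phenyl]prop-2-en-1-one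
Product: 6 [3,4-bis(benzyloxy)-2-(methoxymethoxy)phenyl]{(2S,3R)-3-[4-(benzyloxy)phenyl]oxiran-2-yl}methanone
Conditions: poly-D-leucine, urea–H2O2, DBU, THF, rt
Reagents that add atoms: urea–hydrogen peroxide, NC(N)=O.OO
Why: Juliá–Colonna epoxidation (polypeptide-mediated Weitz–Scheffer reaction) turns the E-enone into the trans epoxide, and poly-D-leucine should give the (2S,3R) enantiomer, the mirror image of the sense known for poly-L-leucine with chalcones, with recrystallisation available to raise the enantiomeric purity.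

Step 5
Reactants: 6 [3,4-bis(benzyloxy)-2-(methoxymethoxy)phenyl]{(2S,3R)-3-[4-(benzyloxy)phenyl]oxiran-2-yl}methanone
Product: 8 (2S,3S)-7,8-bis(benzyloxy)-2-[4-(benzyloxy)phenyl]-3-hydroxy-2,3-dihydro-4H-chromen-4-one, via 2'-hydroxychalcone epoxide 7 (not isolated)
Conditions: conc. HCl, MeOH–THF, 50 °C
Reagents that add atoms: none
Why: acetal cleavage followed by acid-catalysed 6-endo epoxide opening by the freed phenol at the benzylic carbon should give the 2,3-trans dihydroflavonol, with C3 keeping the epoxide configuration and C2 formed by inversion.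

Step 6
Reactants: 8 (2S,3S)-7,8-bis(benzyloxy)-2-[4-(benzyloxy)phenyl]-3-hydroxy-2,3-dihydro-4H-chromen-4-one
Product: 9 (2S,3S)-7,8-bis(benzyloxy)-2-[4-(benzyloxy)phenyl]-3-[(triisopropylsilyl)oxy]-2,3-dihydro-4H-chromen-4-one
Conditions: i-Pr3SiOTf, 2,6-lutidine, CH2Cl2, 0 °C
Reagents that add atoms: triisopropylsilyl trifluoromethanesulfonate, CC(C)[Si](C(C)C)(C(C)C)OS(=O)(=O)C(F)(F)F
Why: silyl ether formation at a secondary alcohol with a hindered, weakly basic amine, mild enough to leave the epimerisable C2 and C3 of the 3-hydroxyflavanone untouched.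

Step 7
Reactants: 9 (2S,3S)-7,8-bis(benzyloxy)-2-[4-(benzyloxy)phenyl]-3-[(triisopropylsilyl)oxy]-2,3-dihydro-4H-chromen-4-one
Product: 10 (2S,3R,4R)-7,8-bis(benzyloxy)-2-[4-(benzyloxy)phenyl]-3-[(triisopropylsilyl)oxy]chroman-4-ol
Conditions: LiBH(s-Bu)3, THF, −78 °C; then H2O
Reagents that add atoms: none
Why: diastereoselective ketone reduction in which the bulky hydride adds on the equatorial trajectory anti to the non-chelating 3-silyloxy group, so the new 4-hydroxyl should be pseudoaxial and cis to the 3-oxygen (4R).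

Step 8
Reactants: 11 2,3,4-trihydroxybenzaldehyde
Product: 12 3,4-bis(benzyloxy)-2-hydroxybenzaldehyde
Conditions: BnBr (2.1 equiv), K2CO3, DMF, rt
Reagents that add atoms: benzyl bromide, BrCc1ccccc1
Why: Williamson ether synthesis with the same selectivity as in step 1, the 2-hydroxyl being protected by its hydrogen bond to the aldehyde.

Step 9
Reactants: 12 3,4-bis(benzyloxy)-2-hydroxybenzaldehyde
Product: 13 3,4-bis(benzyloxy)-2-[(tert-butyldimethylsilyl)oxy]benzaldehyde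
Conditions: t-BuMe2SiCl, imidazole, DMF, rt
Reagents that add atoms: tert-butyldimethylsilyl chloride, CC(C)(C)[Si](C)(C)Cl
Why: imidazole-promoted silylation of the phenol installs the fluoride-labile group that later triggers quinone methide formation.

Step 10
Reactants: 13 3,4-bis(benzyloxy)-2-[(tert-butyldimethylsilyl)oxy]benzaldehyde
Product: 14 3,4-bis(benzyloxy)-2-[(tert-butyldimethylsilyl)oxy]benzoic acid
Conditions: NaClO2, NaH2PO4, 2-methylbut-2-ene, t-BuOH–H2O, rt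
Reagents that add atoms: sodium chlorite, [Na+].[O-]Cl=O
Why: Pinnick oxidation converts the aldehyde into the acid at buffered pH, which aryl silyl and benzyl ethers tolerate; the acid is used directly.

Step 11
Reactants: 14 3,4-bis(benzyloxy)-2-[(tert-butyldimethylsilyl)oxy]benzoic acid; 10 (2S,3R,4R)-7,8-bis(benzyloxy)-2-[4-(benzyloxy)phenyl]-3-[(triisopropylsilyl)oxy]chroman-4-ol
Product: 16 (2S,3S,4R)-7,8-bis(benzyloxy)-2-[4-(benzyloxy)phenyl]-3-[(triisopropylsilyl)oxy]chroman-4-yl 3,4-bis(benzyloxy)-2-[(tert-butyldimethylsilyl)oxy]benzoate, via aroyl chloride 15 (not isolated)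
Conditions: 1-chloro-N,N,2-trimethylprop-1-en-1-amine, CH2Cl2, 0 °C; then 10, pyridine, DMAP, CH2Cl2, rt to 40 °C
Reagents that add atoms: none
Why: nucleophilic acyl substitution through a neutrally generated acid chloride, in which the C4–O bond of 10 is never broken, so the unit B ether stereocentre is retained (the C3 descriptor changes by priority only).

Step 12
Reactants: 16 (2S,3S,4R)-7,8-bis(benzyloxy)-2-[4-(benzyloxy)phenyl]-3-[(triisopropylsilyl)oxy]chroman-4-yl 3,4-bis(benzyloxy)-2-[(tert-butyldimethylsilyl)oxy]benzoate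
Product: 18 {3,4-bis(benzyloxy)-2-[(tert-butyldimethylsilyl)oxy]phenyl}{[(2S,3S,4R)-7,8-bis(benzyloxy)-2-[4-(benzyloxy)phenyl]-3-[(triisopropylsilyl)oxy]chroman-4-yl]oxy}methyl acetate (both acetal epimers), via diisobutylaluminium hemiacetal 17 (not isolated)
Conditions: i-Bu2AlH, CH2Cl2, −78 °C; then pyridine, DMAP, Ac2O, −78 to −20 °C; filtration through Et3N-deactivated silica
Reagents that add atoms: acetic anhydride, CC(=O)OC(C)=O
Why: reductive acetylation of an ester, in which the tetrahedral aluminium hemiacetal persists at −78 °C and is O-acetylated in the flask to the α-acetoxy ether; the acetal epimer mixture is irrelevant because this carbon becomes trigonal in step 15.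

Step 13
Reactants: 4 4-(benzyloxy)benzaldehyde
Product: 19 1-(benzyloxy)-4-ethynylbenzene
Conditions: dimethyl (1-diazo-2-oxopropyl)phosphonate, K2CO3, MeOH, rt
Reagents that add atoms: dimethyl (1-diazo-2-oxopropyl)phosphonate, COP(=O)(OC)C(=[N+]=[N-])C(C)=O
Why: Seyferth–Gilbert homologation with the Ohira–Bestmann reagent converts the aryl aldehyde into the terminal alkyne in one step under mild base.

Step 14
Reactants: 19 1-(benzyloxy)-4-ethynylbenzene; 20 2,2-dimethylpropanoic acid (pivalic acid)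
Product: 21 (Z)-2-[4-(benzyloxy)phenyl]ethenyl 2,2-dimethylpropanoate
Conditions: Ru(CH2C(CH3)CH2)2(Ph2P(CH2)4PPh2) (2 mol%), toluene, 60 °C
Reagents that add atoms: none
Why: ruthenium-catalysed anti-Markovnikov hydro-acyloxylation of a terminal alkyne through a vinylidene complex, which should deliver the carboxylate to the terminal carbon and give the Z-enol ester.

Step 15
Reactants: 18 {3,4-bis(benzyloxy)-2-[(tert-butyldimethylsilyl)oxy]phenyl}{[(2S,3S,4R)-7,8-bis(benzyloxy)-2-[4-(benzyloxy)phenyl]-3-[(triisopropylsilyl)oxy]chroman-4-yl]oxy}methyl acetate; 21 (Z)-2-[4-(benzyloxy)phenyl]ethenyl 2,2-dimethylpropanoate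
Product: 24 (2R,3R,4R)-7,8-bis(benzyloxy)-2-[4-(benzyloxy)phenyl]-4-{[(2S,3R,4R)-7,8-bis(benzyloxy)-2-[4-(benzyloxy)phenyl]-3-[(triisopropylsilyl)oxy]chroman-4-yl]oxy}chroman-3-yl 2,2-dimethylpropanoate, via caesium phenoxide 22 (not isolated), via E-alkoxy-o-quinone methide 23 (not isolated)
Conditions: CsF (3 equiv), 21 (3 equiv), 4 Å molecular sieves, MeCN, 0 °C to rt
Reagents that add atoms: none
Why: Proposed new method: fluoride removes the aryl silyl group of 18, the phenoxide 22 pushes acetate out of the acetal carbon, and the neutral E-configured alkoxy-o-quinone methide 23 is trapped by the electron-rich Z-enol ester 21 in an inverse-electron-demand hetero-Diels–Alder reaction; the closest known reaction type is the fluoride- or acid-triggered generation of o-quinone methides, including alkoxy-substituted ones from salicylaldehyde acetals, and their [4+2] capture by styrenes and enol ethers to give 2,4-disubstituted chromans. Ring C of unit A closes in a concerted, asynchronous [4+2] mode in which C3–C4 runs ahead of O1–C2. The regiochemistry that is needed is secured by the p-benzyloxyphenyl group, which outweighs the acyloxy group, makes the pivaloyloxy-bearing carbon the nucleophilic end and carries the developing positive charge at C2 until O1 closes. C2 and C3 are controlled by the Z geometry of 21 (2,3-cis) and by its endo approach to the E-heterodiene, which puts aryl, pivaloyloxy and the C4 ether oxygen on one face (all-cis). C4 is controlled by the unit B alkoxy group: with the ether s-trans, the unit B C4–H in the plane of the heterodiene and the gauche 3-triisopropylsilyloxy group lying under one face, attack on the open face should give 4R. Since the heterodiene is neutral, neither benzylic C4–O bond should ionise, and the hindered pivalate should resist acyl transfer to the phenoxide.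

Step 16
Reactants: 24 (2R,3R,4R)-7,8-bis(benzyloxy)-2-[4-(benzyloxy)phenyl]-4-{[(2S,3R,4R)-7,8-bis(benzyloxy)-2-[4-(benzyloxy)phenyl]-3-[(triisopropylsilyl)oxy]chroman-4-yl]oxy}chroman-3-yl 2,2-dimethylpropanoate
Product: 25 (2R,3R,4R)-7,8-bis(benzyloxy)-2-[4-(benzyloxy)phenyl]-4-{[(2S,3R,4R)-7,8-bis(benzyloxy)-2-[4-(benzyloxy)phenyl]-3-[(triisopropylsilyl)oxy]chroman-4-yl]oxy}chroman-3-ol
Conditions: i-Bu2AlH, CH2Cl2, −78 °C
Reagents that add atoms: none
Why: reductive cleavage of the hindered ester by hydride, a non-acidic and non-solvolytic way to free the unit A 3-hydroxyl without touching the dibenzylic ether or the silyl ether.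

Step 17
Reactants: 25 (2R,3R,4R)-7,8-bis(benzyloxy)-2-[4-(benzyloxy)phenyl]-4-{[(2S,3R,4R)-7,8-bis(benzyloxy)-2-[4-(benzyloxy)phenyl]-3-[(triisopropylsilyl)oxy]chroman-4-yl]oxy}chroman-3-ol
Product: 26 (2R,3R,4R)-7,8-bis(benzyloxy)-2-[4-(benzyloxy)phenyl]-4-{[(2S,3R,4R)-7,8-bis(benzyloxy)-2-[4-(benzyloxy)phenyl]-3-hydroxychroman-4-yl]oxy}chroman-3-ol
Conditions: Bu4NF, AcOH, THF, rt
Reagents that add atoms: none
Why: fluoride-mediated desilylation of the secondary silyl ether under buffered conditions, which leaves benzyl ethers and the inter-unit ether alone.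

Step 18
Reactants: 26 (2R,3R,4R)-7,8-bis(benzyloxy)-2-[4-(benzyloxy)phenyl]-4-{[(2S,3R,4R)-7,8-bis(benzyloxy)-2-[4-(benzyloxy)phenyl]-3-hydroxychroman-4-yl]oxy}chroman-3-ol
Product: 27 (2R,3R,4R)-2-(4-hydroxyphenyl)-4-{[(2S,3R,4R)-3,7,8-trihydroxy-2-(4-hydroxyphenyl)chroman-4-yl]oxy}chromane-3,7,8-triol (CNP0241481.1)
Conditions: H2 (1 atm), Pd(OH)2 on carbon, THF–MeOH, rt, stopped at full conversion
Reagents that add atoms: none
Why: catalytic hydrogenolysis of six aryl benzyl ethers, which are cleaved much faster than the hindered secondary dibenzylic ether and the cyclic C2–O1 bonds, so neutral conditions and a short reaction time should leave the skeleton and all six stereocentres intact.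

**Compound list**

1 | 1-(2,3,4-trihydroxyphenyl)ethan-1-one | CC(=O)c1ccc(O)c(O)c1O | starting material
2 | 1-[3,4-bis(benzyloxy)-2-hydroxyphenyl]ethan-1-one | CC(=O)c1ccc(OCc2ccccc2)c(OCc2ccccc2)c1O | intermediate
3 | 1-[3,4-bis(benzyloxy)-2-(methoxymethoxy)phenyl]ethan-1-one | CC(=O)c1ccc(OCc2ccccc2)c(OCc2ccccc2)c1OCOC | intermediate
4 | 4-(benzyloxy)benzaldehyde | O=Cc1ccc(OCc2ccccc2)cc1 | starting material
5 | (E)-1-[3,4-bis(benzyloxy)-2-(methoxymethoxy)phenyl]-3-[4-(benzyloxy)phenyl]prop-2-en-1-one | COCOc1c(C(=O)/C=C/c2ccc(OCc3ccccc3)cc2)ccc(OCc2ccccc2)c1OCc1ccccc1 | intermediate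
6 | [3,4-bis(benzyloxy)-2-(methoxymethoxy)phenyl]{(2S,3R)-3-[4-(benzyloxy)phenyl]oxiran-2-yl}methanone | COCOc1c(C(=O)[C@H]2O[C@@H]2c2ccc(OCc3ccccc3)cc2)ccc(OCc2ccccc2)c1OCc1ccccc1 | intermediate
7 | [3,4-bis(benzyloxy)-2-hydroxyphenyl]{(2S,3R)-3-[4-(benzyloxy)phenyl]oxiran-2-yl}methanone | Oc1c(C(=O)[C@H]2O[C@@H]2c2ccc(OCc3ccccc3)cc2)ccc(OCc2ccccc2)c1OCc1ccccc1 | intermediate (not isolated)
8 | (2S,3S)-7,8-bis(benzyloxy)-2-[4-(benzyloxy)phenyl]-3-hydroxy-2,3-dihydro-4H-chromen-4-one (2,3-trans) | O=C1c2ccc(OCc3ccccc3)c(OCc3ccccc3)c2O[C@@H](c2ccc(OCc3ccccc3)cc2)[C@@H]1O | intermediate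
9 | (2S,3S)-7,8-bis(benzyloxy)-2-[4-(benzyloxy)phenyl]-3-[(triisopropylsilyl)oxy]-2,3-dihydro-4H-chromen-4-one | O=C1c2ccc(OCc3ccccc3)c(OCc3ccccc3)c2O[C@@H](c2ccc(OCc3ccccc3)cc2)[C@@H]1O[Si](C(C)C)(C(C)C)C(C)C | intermediate
10 | (2S,3R,4R)-7,8-bis(benzyloxy)-2-[4-(benzyloxy)phenyl]-3-[(triisopropylsilyl)oxy]chroman-4-ol (2,3-trans-3,4-cis) | O[C@@H]1c2ccc(OCc3ccccc3)c(OCc3ccccc3)c2O[C@@H](c2ccc(OCc3ccccc3)cc2)[C@@H]1O[Si](C(C)C)(C(C)C)C(C)C | intermediate
11 | 2,3,4-trihydroxybenzaldehyde | O=Cc1ccc(O)c(O)c1O | starting material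
12 | 3,4-bis(benzyloxy)-2-hydroxybenzaldehyde | O=Cc1ccc(OCc2ccccc2)c(OCc2ccccc2)c1O | intermediate
13 | 3,4-bis(benzyloxy)-2-[(tert-butyldimethylsilyl)oxy]benzaldehyde | O=Cc1ccc(OCc2ccccc2)c(OCc2ccccc2)c1O[Si](C)(C)C(C)(C)C | intermediate
14 | 3,4-bis(benzyloxy)-2-[(tert-butyldimethylsilyl)oxy]benzoic acid | OC(=O)c1ccc(OCc2ccccc2)c(OCc2ccccc2)c1O[Si](C)(C)C(C)(C)C | intermediate
15 | 3,4-bis(benzyloxy)-2-[(tert-butyldimethylsilyl)oxy]benzoyl chloride | ClC(=O)c1ccc(OCc2ccccc2)c(OCc2ccccc2)c1O[Si](C)(C)C(C)(C)C | intermediate (not isolated)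
16 | (2S,3S,4R)-7,8-bis(benzyloxy)-2-[4-(benzyloxy)phenyl]-3-[(triisopropylsilyl)oxy]chroman-4-yl 3,4-bis(benzyloxy)-2-[(tert-butyldimethylsilyl)oxy]benzoate (4-O-aroyl derivative of 10, same spatial arrangement) | O=C(O[C@@H]1c2ccc(OCc3ccccc3)c(OCc3ccccc3)c2O[C@@H](c2ccc(OCc3ccccc3)cc2)[C@@H]1O[Si](C(C)C)(C(C)C)C(C)C)c1ccc(OCc2ccccc2)c(OCc2ccccc2)c1O[Si](C)(C)C(C)(C)C | intermediate
17 | diisobutylaluminium alkoxide of the hemiacetal formed by hydride addition to the ester carbonyl of 16 (both epimers) | CC(C)C[Al](CC(C)C)OC(O[C@@H]1c2ccc(OCc3ccccc3)c(OCc3ccccc3)c2O[C@@H](c2ccc(OCc3ccccc3)cc2)[C@@H]1O[Si](C(C)C)(C(C)C)C(C)C)c1ccc(OCc2ccccc2)c(OCc2ccccc2)c1O[Si](C)(C)C(C)(C)C | intermediate (not isolated)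
18 | {3,4-bis(benzyloxy)-2-[(tert-butyldimethylsilyl)oxy]phenyl}{[(2S,3S,4R)-7,8-bis(benzyloxy)-2-[4-(benzyloxy)phenyl]-3-[(triisopropylsilyl)oxy]chroman-4-yl]oxy}methyl acetate (both acetal epimers) | CC(=O)OC(O[C@@H]1c2ccc(OCc3ccccc3)c(OCc3ccccc3)c2O[C@@H](c2ccc(OCc3ccccc3)cc2)[C@@H]1O[Si](C(C)C)(C(C)C)C(C)C)c1ccc(OCc2ccccc2)c(OCc2ccccc2)c1O[Si](C)(C)C(C)(C)C | intermediate
19 | 1-(benzyloxy)-4-ethynylbenzene | C#Cc1ccc(OCc2ccccc2)cc1 | intermediate
20 | 2,2-dimethylpropanoic acid (pivalic acid) | CC(C)(C)C(=O)O | starting material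
21 | (Z)-2-[4-(benzyloxy)phenyl]ethenyl 2,2-dimethylpropanoate | CC(C)(C)C(=O)O/C=C\c1ccc(OCc2ccccc2)cc1 | intermediate
22 | caesium 2-(acetoxy{[(2S,3S,4R)-7,8-bis(benzyloxy)-2-[4-(benzyloxy)phenyl]-3-[(triisopropylsilyl)oxy]chroman-4-yl]oxy}methyl)-5,6-bis(benzyloxy)phenolate | [Cs+].CC(=O)OC(O[C@@H]1c2ccc(OCc3ccccc3)c(OCc3ccccc3)c2O[C@@H](c2ccc(OCc3ccccc3)cc2)[C@@H]1O[Si](C(C)C)(C(C)C)C(C)C)c1ccc(OCc2ccccc2)c(OCc2ccccc2)c1[O-] | intermediate (not isolated)
23 | (6E)-2,3-bis(benzyloxy)-6-({[(2S,3R,4R)-7,8-bis(benzyloxy)-2-[4-(benzyloxy)phenyl]-3-[(triisopropylsilyl)oxy]chroman-4-yl]oxy}methylidene)cyclohexa-2,4-dien-1-one | O=C1C(OCc2ccccc2)=C(OCc2ccccc2)C=C/C1=C\O[C@@H]1c2ccc(OCc3ccccc3)c(OCc3ccccc3)c2O[C@@H](c2ccc(OCc3ccccc3)cc2)[C@@H]1O[Si](C(C)C)(C(C)C)C(C)C | intermediate (not isolated)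
24 | (2R,3R,4R)-7,8-bis(benzyloxy)-2-[4-(benzyloxy)phenyl]-4-{[(2S,3R,4R)-7,8-bis(benzyloxy)-2-[4-(benzyloxy)phenyl]-3-[(triisopropylsilyl)oxy]chroman-4-yl]oxy}chroman-3-yl 2,2-dimethylpropanoate | c1ccccc1COc1ccc([C@H]2Oc3c(ccc(OCc4ccccc4)c3OCc3ccccc3)[C@@H](O[C@@H]3c4ccc(OCc5ccccc5)c(OCc5ccccc5)c4O[C@@H](c4ccc(OCc5ccccc5)cc4)[C@@H]3O[Si](C(C)C)(C(C)C)C(C)C)[C@H]2OC(=O)C(C)(C)C)cc1 | intermediate
25 | (2R,3R,4R)-7,8-bis(benzyloxy)-2-[4-(benzyloxy)phenyl]-4-{[(2S,3R,4R)-7,8-bis(benzyloxy)-2-[4-(benzyloxy)phenyl]-3-[(triisopropylsilyl)oxy]chroman-4-yl]oxy}chroman-3-ol | c1ccccc1COc1ccc([C@H]2Oc3c(ccc(OCc4ccccc4)c3OCc3ccccc3)[C@@H](O[C@@H]3c4ccc(OCc5ccccc5)c(OCc5ccccc5)c4O[C@@H](c4ccc(OCc5ccccc5)cc4)[C@@H]3O[Si](C(C)C)(C(C)C)C(C)C)[C@H]2O)cc1 | intermediate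
26 | (2R,3R,4R)-7,8-bis(benzyloxy)-2-[4-(benzyloxy)phenyl]-4-{[(2S,3R,4R)-7,8-bis(benzyloxy)-2-[4-(benzyloxy)phenyl]-3-hydroxychroman-4-yl]oxy}chroman-3-ol | c1ccccc1COc1ccc([C@H]2Oc3c(ccc(OCc4ccccc4)c3OCc3ccccc3)[C@@H](O[C@@H]3c4ccc(OCc5ccccc5)c(OCc5ccccc5)c4O[C@@H](c4ccc(OCc5ccccc5)cc4)[C@@H]3O)[C@H]2O)cc1 | intermediate
27 | (2R,3R,4R)-2-(4-hydroxyphenyl)-4-{[(2S,3R,4R)-3,7,8-trihydroxy-2-(4-hydroxyphenyl)chroman-4-yl]oxy}chromane-3,7,8-triol | Oc1ccc([C@H]2Oc3c(ccc(O)c3O)[C@@H](O[C@@H]3c4ccc(O)c(O)c4O[C@@H](c4ccc(O)cc4)[C@@H]3O)[C@H]2O)cc1 | target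

**Summary**

Total step count: 18.
Longest linear sequence: 13 steps (steps 1–7, 11, 12, 15, 16, 17, 18).

Steps most likely to fail:

1. Step 15. The donor-stabilised heterodiene may react too slowly with the enol ester, so that hydrolytic collapse or acyl transfer wins, or the unit B alkoxy group may give poor facial selectivity. The fallback uses known reactions, sets out from chalcone 5 and alcohol 10 and returns at 25. Chalcone 5 is epoxidised as in step 4 but with poly-L-leucine to give [3,4-bis(benzyloxy)-2-(methoxymethoxy)phenyl]{(2R,3S)-3-[4-(benzyloxy)phenyl]oxiran-2-yl}methanone F1. HCl in MeOH–THF converts this into (2R,3R)-7,8-bis(benzyloxy)-2-[4-(benzyloxy)phenyl]-3-hydroxy-2,3-dihydro-4H-chromen-4-one F2. NaBH4 in MeOH–THF should give the 2,3-trans-3,4-trans diol (2R,3S,4R)-7,8-bis(benzyloxy)-2-[4-(benzyloxy)phenyl]chromane-3,4-diol F3. Benzyl mercaptan in AcOH exchanges the benzylic 4-hydroxyl for sulfur to give (2R,3R)-4-(benzylsulfanyl)-7,8-bis(benzyloxy)-2-[4-(benzyloxy)phenyl]chroman-3-ol F4. AgBF4 with 2,6-di-tert-butyl-4-methylpyridine in CH2Cl2 at −40 °C ionises F4 selectively in the presence of 10. Capture of the unit A cation anti to its 3-hydroxyl should give the 3,4-trans ether (2R,3S,4R)-7,8-bis(benzyloxy)-2-[4-(benzyloxy)phenyl]-4-{[(2S,3R,4R)-7,8-bis(benzyloxy)-2-[4-(benzyloxy)phenyl]-3-[(triisopropylsilyl)oxy]chroman-4-yl]oxy}chroman-3-ol F5, in which only C3 of unit A has the wrong configuration. Dess–Martin oxidation gives the ketone (2R,4R)-7,8-bis(benzyloxy)-2-[4-(benzyloxy)phenyl]-4-{[(2S,3R,4R)-7,8-bis(benzyloxy)-2-[4-(benzyloxy)phenyl]-3-[(triisopropylsilyl)oxy]chroman-4-yl]oxy}chroman-3-one F6. LiBH(s-Bu)3 at −78 °C, adding from the face opposite the cis-disposed 2-aryl and 4-alkoxy groups, should then give the all-cis alcohol 25.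

2. Step 12. The aluminium hemiacetal may collapse before it is acetylated, leading to over-reduction, or the very electron-rich α-acetoxy ether may ionise during isolation. The fallback sets out from aldehyde 13 and alcohol 10 and returns at 18. Aldehyde 13 is treated with acetyl chloride and catalytic ZnCl2 in CH2Cl2 at −20 °C to give the α-chloroalkyl ester chloro{3,4-bis(benzyloxy)-2-[(tert-butyldimethylsilyl)oxy]phenyl}methyl acetate F7. Its chloride is displaced by 10 with i-Pr2NEt in CH2Cl2 at −40 °C, so the acetal carbon is assembled by substitution instead of by ester reduction.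

3. Step 5. Opening of the epoxide with carbocation character at the p-benzyloxybenzylic carbon may erode the configuration at C2, or methanol may open the epoxide in competition with the phenol. The fallback sets out from acetophenone 2 and returns at 8. Condensation with N,N-dimethylformamide dimethyl acetal gives (E)-1-[3,4-bis(benzyloxy)-2-hydroxyphenyl]-3-(dimethylamino)prop-2-en-1-one F8, and HCl in CH2Cl2 closes it to 7,8-bis(benzyloxy)-4H-chromen-4-one F9. Conjugate addition of 4-(benzyloxy)phenylboronic acid, catalysed by Pd(OCOCF3)2 with the t-BuPyOx enantiomer that gives the 2R product, gives (2R)-7,8-bis(benzyloxy)-2-[4-(benzyloxy)phenyl]-2,3-dihydro-4H-chromen-4-one F10. Me3SiOTf and Et3N give the silyl enol ether (2R)-7,8-bis(benzyloxy)-2-[4-(benzyloxy)phenyl]-4-[(trimethylsilyl)oxy]-2H-chromene F11. Rubottom oxidation with dimethyldioxirane anti to the 2-aryl group, followed by mild acidic work-up, should give 8.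

**Further compounds**

F1 | step 15 | [3,4-bis(benzyloxy)-2-(methoxymethoxy)phenyl]{(2R,3S)-3-[4-(benzyloxy)phenyl]oxiran-2-yl}methanone | COCOc1c(C(=O)[C@@H]2O[C@H]2c2ccc(OCc3ccccc3)cc2)ccc(OCc2ccccc2)c1OCc1ccccc1
F2 | step 15 | (2R,3R)-7,8-bis(benzyloxy)-2-[4-(benzyloxy)phenyl]-3-hydroxy-2,3-dihydro-4H-chromen-4-one | O=C1c2ccc(OCc3ccccc3)c(OCc3ccccc3)c2O[C@H](c2ccc(OCc3ccccc3)cc2)[C@H]1O
F3 | step 15 | (2R,3S,4R)-7,8-bis(benzyloxy)-2-[4-(benzyloxy)phenyl]chromane-3,4-diol | O[C@@H]1c2ccc(OCc3ccccc3)c(OCc3ccccc3)c2O[C@H](c2ccc(OCc3ccccc3)cc2)[C@H]1O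
F4 | step 15 | (2R,3R)-4-(benzylsulfanyl)-7,8-bis(benzyloxy)-2-[4-(benzyloxy)phenyl]chroman-3-ol (2,3-trans, C4 epimers) | c1ccccc1CSC1c2ccc(OCc3ccccc3)c(OCc3ccccc3)c2O[C@H](c2ccc(OCc3ccccc3)cc2)[C@H]1O
F5 | step 15 | (2R,3S,4R)-7,8-bis(benzyloxy)-2-[4-(benzyloxy)phenyl]-4-{[(2S,3R,4R)-7,8-bis(benzyloxy)-2-[4-(benzyloxy)phenyl]-3-[(triisopropylsilyl)oxy]chroman-4-yl]oxy}chroman-3-ol | c1ccccc1COc1ccc([C@H]2Oc3c(ccc(OCc4ccccc4)c3OCc3ccccc3)[C@@H](O[C@@H]3c4ccc(OCc5ccccc5)c(OCc5ccccc5)c4O[C@@H](c4ccc(OCc5ccccc5)cc4)[C@@H]3O[Si](C(C)C)(C(C)C)C(C)C)[C@@H]2O)cc1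
F6 | step 15 | (2R,4R)-7,8-bis(benzyloxy)-2-[4-(benzyloxy)phenyl]-4-{[(2S,3R,4R)-7,8-bis(benzyloxy)-2-[4-(benzyloxy)phenyl]-3-[(triisopropylsilyl)oxy]chroman-4-yl]oxy}chroman-3-one | c1ccccc1COc1ccc([C@H]2Oc3c(ccc(OCc4ccccc4)c3OCc3ccccc3)[C@@H](O[C@@H]3c4ccc(OCc5ccccc5)c(OCc5ccccc5)c4O[C@@H](c4ccc(OCc5ccccc5)cc4)[C@@H]3O[Si](C(C)C)(C(C)C)C(C)C)C2=O)cc1
F7 | step 12 | chloro{3,4-bis(benzyloxy)-2-[(tert-butyldimethylsilyl)oxy]phenyl}methyl acetate (racemic) | CC(=O)OC(Cl)c1ccc(OCc2ccccc2)c(OCc2ccccc2)c1O[Si](C)(C)C(C)(C)C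
F8 | step 5 | (E)-1-[3,4-bis(benzyloxy)-2-hydroxyphenyl]-3-(dimethylamino)prop-2-en-1-one | CN(C)/C=C/C(=O)c1ccc(OCc2ccccc2)c(OCc2ccccc2)c1O
F9 | step 5 | 7,8-bis(benzyloxy)-4H-chromen-4-one | O=c1ccoc2c(OCc3ccccc3)c(OCc3ccccc3)ccc12
F10 | step 5 | (2R)-7,8-bis(benzyloxy)-2-[4-(benzyloxy)phenyl]-2,3-dihydro-4H-chromen-4-one | O=C1c2ccc(OCc3ccccc3)c(OCc3ccccc3)c2O[C@@H](c2ccc(OCc3ccccc3)cc2)C1
F11 | step 5 | (2R)-7,8-bis(benzyloxy)-2-[4-(benzyloxy)phenyl]-4-[(trimethylsilyl)oxy]-2H-chromene | C[Si](C)(C)OC1=C[C@H](c2ccc(OCc3ccccc3)cc2)Oc2c1ccc(OCc1ccccc1)c2OCc1ccccc1
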